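**Retrosynthetic overview**
1. The route rests on the C3'=C4' alkene of ring D (2H-pyran: O1' on C10, gem-dimethyl C2', C3'=C4', C4' on C11). It is the only disubstituted alkene, and its two carbons hang from the tetrasubstituted C10=C11 alkene of oxepine ring C, which holds them cis. Ring D is therefore closed last, by ring-closing metathesis between a C11 vinyl group and the vinyl group of a C10 O-(1,1-dimethylallyl) enol ether.
2. The diene goes back to a C10-chloro, C11-formyl alkene: the C10–O bond by addition–elimination of the tertiary allylic alkoxide, the C11 vinyl group by Wittig methylenation. The chloro enal comes from Vilsmeier–Haack–Arnold chloroformylation of the dibenzo[b,f]oxepin-10(11H)-one.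
3. The ring A prenyl group is placed on C2 by bromination and Stille coupling at the ketone stage. The phenols travel as methyl ethers through the acidic early steps and as triisopropylsilyl ethers afterwards.
4. Ring C comes from an Ullmann diaryl ether coupling and an intramolecular Friedel–Crafts acylation. Order of ring formation: rings A and B are bought, ring C closes in step 2, ring D in step 10.

Key step: step 10

Remark: atoms are numbered on the dibenzo[b,f]oxepine skeleton throughout (ring A = C1–C4, C4a, C11a; ring B = C5a, C6–C9, C9a; ring C has O5, C10 next to ring B and C11 next to ring A). Triisopropylsilyl ethers are chosen for the phenols because they are expected to withstand the alkoxide of step 8 better than smaller silyl ethers.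

**Route**

Step 1
Reactants: 1 2-bromo-4-methoxyphenylacetic acid; 2 3-methoxyphenol
Product: 3 2-[4-methoxy-2-(3-methoxyphenoxy)phenyl]acetic acid
Conditions: CuI (10 mol %), N,N-dimethylglycine hydrochloride (20 mol %), Cs2CO3 (3 equiv), 1,4-dioxane, 100 °C; acidic aqueous work-up
Reagents that add atoms: none
Why: Ullmann diaryl ether coupling of an aryl bromide with a phenol under ligand-assisted CuI catalysis; the C–Br bond is the only carbon–halogen bond and the carboxylate is a spectator.

Step 2
Reactants: 3 2-[4-methoxy-2-(3-methoxyphenoxy)phenyl]acetic acid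
Product: 4 3,7-dimethoxydibenzo[b,f]oxepin-10(11H)-one
Conditions: Eaton's reagent (P2O5 in MeSO3H), 25 → 50 °C; ice water
Reagents that add atoms: none
Why: Intramolecular Friedel–Crafts acylation closes the seven-membered ring C at the position of the 3-methoxyphenoxy ring that is ortho to the bridging oxygen and para to OMe, the other ortho position being crowded between two oxygens.

Step 3
Reactants: 4 3,7-dimethoxydibenzo[b,f]oxepin-10(11H)-one
Product: 5 2-bromo-3,7-dimethoxydibenzo[b,f]oxepin-10(11H)-one
Conditions: NBS (1.0 equiv), DMF, 0 °C → rt, dark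
Reagents that add atoms: N-bromosuccinimide, O=C1CCC(=O)N1Br
Why: Electrophilic aromatic bromination should go to C2 of ring A (ortho to OMe, para to the bridging oxygen), since ring B is deactivated by conjugation with the C10 ketone and C4 lies between two oxygens.

Step 4
Reactants: 5 2-bromo-3,7-dimethoxydibenzo[b,f]oxepin-10(11H)-one
Product: 6 2-bromo-3,7-dihydroxydibenzo[b,f]oxepin-10(11H)-one
Conditions: BBr3 (5 equiv), CH2Cl2, −78 °C → rt; then H2O
Reagents that add atoms: none
Why: Lewis-acid cleavage of both aryl methyl ethers by BBr3, done before the acid-sensitive prenyl group is present; the diaryl ether, ketone and aryl bromide are inert.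

Step 5
Reactants: 6 2-bromo-3,7-dihydroxydibenzo[b,f]oxepin-10(11H)-one
Product: 7 2-bromo-3,7-bis(triisopropylsilyloxy)dibenzo[b,f]oxepin-10(11H)-one
Conditions: i-Pr3SiCl (2.5 equiv), imidazole (5 equiv), DMF, rt → 40 °C
Reagents that add atoms: chlorotriisopropylsilane, CC(C)[Si](Cl)(C(C)C)C(C)C
Why: O-silylation of both phenols with a silyl chloride and imidazole, a base too weak to enolise and O-silylate the ketone.

Step 6
Reactants: 7 2-bromo-3,7-bis(triisopropylsilyloxy)dibenzo[b,f]oxepin-10(11H)-one; 8 tributyl(3-methylbut-2-enyl)stannane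
Product: 9 2-(3-methylbut-2-enyl)-3,7-bis(triisopropylsilyloxy)dibenzo[b,f]oxepin-10(11H)-one
Conditions: Pd(PPh3)4 (5 mol %), DMF, 95 °C
Reagents that add atoms: none
Why: Stille coupling: zerovalent palladium inserts into the C2–Br bond and the allyl group is transferred from tin at its unsubstituted terminus to give the linear prenyl arene, under base-free conditions that leave the enolisable ketone and the silyl ethers alone.

Step 7
Reactants: 9 2-(3-methylbut-2-enyl)-3,7-bis(triisopropylsilyloxy)dibenzo[b,f]oxepin-10(11H)-one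
Product: 11 10-chloro-2-(3-methylbut-2-enyl)-3,7-bis(triisopropylsilyloxy)dibenzo[b,f]oxepine-11-carbaldehyde, via chlorovinyl iminium salt 10 (not isolated)
Conditions: POCl3 (2.5 equiv), DMF (5 equiv), CH2Cl2, 0 → 40 °C; then ice water, pH 6–7
Reagents that add atoms: N,N-dimethylformamide, CN(C)C=O; phosphoryl chloride, O=P(Cl)(Cl)Cl; water, O
Why: Vilsmeier–Haack–Arnold chloroformylation of an enolisable aryl benzyl ketone: the enol is C-formylated at C11, the C10 oxygen is activated and replaced by chloride, and the resulting 3-chloropropeniminium salt is hydrolysed to the β-chlorovinyl aldehyde; C2 of ring A is already occupied and ring B is deactivated by the conjugated iminium.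

Step 8
Reactants: 11 10-chloro-2-(3-methylbut-2-enyl)-3,7-bis(triisopropylsilyloxy)dibenzo[b,f]oxepine-11-carbaldehyde; 12 2-methylbut-3-en-2-ol
Product: 14 10-(2-methylbut-3-en-2-yloxy)-2-(3-methylbut-2-enyl)-3,7-bis(triisopropylsilyloxy)dibenzo[b,f]oxepine-11-carbaldehyde, via potassium 2-methylbut-3-en-2-olate 13 (not isolated)
Conditions: 12 (1.5 equiv), KN(SiMe3)2 (1.3 equiv), THF, −40 °C; then 11, −40 → 0 °C; pH 7 buffer
Reagents that add atoms: none
Why: Nucleophilic vinylic substitution by addition–elimination: the alkoxide adds to C10, the β-carbon of the chloro enal, and chloride leaves; the aldehyde has no acidic hydrogen and the seven-membered ring rules out fragmentation to an alkyne.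

Step 9
Reactants: 14 10-(2-methylbut-3-en-2-yloxy)-2-(3-methylbut-2-enyl)-3,7-bis(triisopropylsilyloxy)dibenzo[b,f]oxepine-11-carbaldehyde
Product: 15 11-ethenyl-10-(2-methylbut-3-en-2-yloxy)-2-(3-methylbut-2-enyl)-3,7-bis(triisopropylsilyloxy)dibenzo[b,f]oxepine
Conditions: Ph3PCH3Br (1.6 equiv), KN(SiMe3)2 (1.5 equiv), THF, 0 °C; then 14, −78 → 0 °C; Et3N-deactivated silica, used at once
Reagents that add atoms: methyltriphenylphosphonium bromide, C[P+](c1ccccc1)(c1ccccc1)c1ccccc1.[Br-]
Why: Wittig methylenation of the C11 aldehyde by the non-stabilised ylide, run cold and without free base so that the tertiary allyl enol ether neither undergoes its (3,3) shift nor loses the allyl group.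

Step 10
Reactants: 15 11-ethenyl-10-(2-methylbut-3-en-2-yloxy)-2-(3-methylbut-2-enyl)-3,7-bis(triisopropylsilyloxy)dibenzo[b,f]oxepine
Product: 16 bis(triisopropylsilyl) ether of the target
Conditions: second-generation Grubbs catalyst RuCl2(=CHPh)(H2IMes)(PCy3) (5–10 mol %), CH2Cl2 (0.005 M), argon sparge, 25 °C
Reagents that add atoms: none
Why: Ring-closing olefin metathesis: the ruthenium benzylidene exchanges onto one terminal vinyl group (most likely the less hindered one on C11), the new alkylidene adds (2+2) to the vinyl group of the 1,1-dimethylallyl ether, and the ruthenacyclobutane cycloreverts to form the C3'=C4' bond and a Ru=CH2 carrier that releases ethylene. The closest known reaction is the metathesis closure of 1,1-dimethylallyl 2-vinylaryl ethers to 2,2-dimethyl-2H-chromenes, with the arene replaced here by the C10=C11 enol ether alkene. Ring D closes as a six-membered ring because C10=C11 holds the two vinyl-bearing atoms cis and the gem-dimethyl carbon C2' favours the folded conformer. No stereocentre is formed and the new alkene is cis by ring constraint. The step needs chemoselection for the two terminal vinyl groups over the trisubstituted prenyl alkene of ring A and the tetrasubstituted C10=C11 alkene, which their higher substitution secures, and neither of those can give an unstrained ring. It must also outrun the (3,3) shift of the allyl enol ether, which ambient temperature and high dilution should secure.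

Step 11
Reactants: 16 bis(triisopropylsilyl) ether of the target
Product: 17 target
Conditions: Bu4NF (2.5 equiv), AcOH (2.5 equiv), THF, 0 °C
Reagents that add atoms: none
Why: Fluoride-induced cleavage of both aryl silyl ethers, buffered with acetic acid so that the ortho-prenyl phenol and the 2H-pyran enol ether meet neither strong acid nor strong base.

**Compound list**
1 | 2-bromo-4-methoxyphenylacetic acid | COc1ccc(CC(=O)O)c(Br)c1 | starting material
2 | 3-methoxyphenol | COc1cccc(O)c1 | starting material
3 | 2-[4-methoxy-2-(3-methoxyphenoxy)phenyl]acetic acid | COc1ccc(CC(=O)O)c(Oc2cccc(OC)c2)c1 | intermediate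
4 | 3,7-dimethoxydibenzo[b,f]oxepin-10(11H)-one | COc1ccc2c(c1)Oc1cc(OC)ccc1C(=O)C2 | intermediate
5 | 2-bromo-3,7-dimethoxydibenzo[b,f]oxepin-10(11H)-one | COc1cc2c(cc1Br)CC(=O)c1ccc(OC)cc1O2 | intermediate
6 | 2-bromo-3,7-dihydroxydibenzo[b,f]oxepin-10(11H)-one | Oc1cc2c(cc1Br)CC(=O)c1ccc(O)cc1O2 | intermediate
7 | 2-bromo-3,7-bis(triisopropylsilyloxy)dibenzo[b,f]oxepin-10(11H)-one | CC(C)[Si](C(C)C)(C(C)C)Oc1cc2c(cc1Br)CC(=O)c1ccc(O[Si](C(C)C)(C(C)C)C(C)C)cc1O2 | intermediate
8 | tributyl(3-methylbut-2-enyl)stannane | CCCC[Sn](CCCC)(CCCC)CC=C(C)C | starting material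
9 | 2-(3-methylbut-2-enyl)-3,7-bis(triisopropylsilyloxy)dibenzo[b,f]oxepin-10(11H)-one | CC(C)=CCc1cc2c(cc1O[Si](C(C)C)(C(C)C)C(C)C)Oc1cc(O[Si](C(C)C)(C(C)C)C(C)C)ccc1C(=O)C2 | intermediate
10 | chlorovinyl iminium salt: N-{[10-chloro-2-(3-methylbut-2-enyl)-3,7-bis(triisopropylsilyloxy)dibenzo[b,f]oxepin-11-yl]methylidene}-N-methylmethanaminium chloride | CC(C)=CCc1cc2c(cc1O[Si](C(C)C)(C(C)C)C(C)C)Oc1cc(O[Si](C(C)C)(C(C)C)C(C)C)ccc1C(Cl)=C2C=[N+](C)C.[Cl-] | intermediate
11 | 10-chloro-2-(3-methylbut-2-enyl)-3,7-bis(triisopropylsilyloxy)dibenzo[b,f]oxepine-11-carbaldehyde | CC(C)=CCc1cc2c(cc1O[Si](C(C)C)(C(C)C)C(C)C)Oc1cc(O[Si](C(C)C)(C(C)C)C(C)C)ccc1C(Cl)=C2C=O | intermediate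
12 | 2-methylbut-3-en-2-ol | C=CC(C)(C)O | starting material
13 | potassium 2-methylbut-3-en-2-olate | C=CC(C)(C)[O-].[K+] | intermediate
14 | 10-(2-methylbut-3-en-2-yloxy)-2-(3-methylbut-2-enyl)-3,7-bis(triisopropylsilyloxy)dibenzo[b,f]oxepine-11-carbaldehyde | CC(C)=CCc1cc2c(cc1O[Si](C(C)C)(C(C)C)C(C)C)Oc1cc(O[Si](C(C)C)(C(C)C)C(C)C)ccc1C(OC(C)(C)C=C)=C2C=O | intermediate
15 | 11-ethenyl-10-(2-methylbut-3-en-2-yloxy)-2-(3-methylbut-2-enyl)-3,7-bis(triisopropylsilyloxy)dibenzo[b,f]oxepine | CC(C)=CCc1cc2c(cc1O[Si](C(C)C)(C(C)C)C(C)C)Oc1cc(O[Si](C(C)C)(C(C)C)C(C)C)ccc1C(OC(C)(C)C=C)=C2C=C | intermediate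
16 | bis(triisopropylsilyl) ether of the target | CC(C)=CCc1cc2c(cc1O[Si](C(C)C)(C(C)C)C(C)C)Oc1cc(O[Si](C(C)C)(C(C)C)C(C)C)ccc1C1=C2C=CC(C)(C)O1 | intermediate
17 | target | CC(C)=CCc1cc2c(cc1O)Oc1cc(O)ccc1C1=C2C=CC(C)(C)O1 | target

**Step count and risks**
Total step count: 11. Longest linear sequence: 11 steps (1 → 17).

Steps most likely to fail:

1. Step 10 (ring-closing metathesis). The catalyst may be arrested as a donor-stabilised vinylalkylidene after loading at the C11 vinyl group, because that carbene is conjugated with the enol ether oxygen. Turnover at the neopentyl-type vinyl group next to C2' may be slow. On warming, the (3,3) shift of the allyl enol ether or acid-promoted loss of the tertiary allyl group may take over. Fallback: ring D is closed by an oxa-6π electrocyclisation instead, setting out from 9 and returning at 16. Ketone 9 would be deprotonated with LiN(i-Pr)2 in THF at −78 °C to the lithium enolate F1, which should add to 3-methylbut-2-enal to give the β-hydroxy ketone F2 as a mixture of diastereomers. Treatment with MeSO2Cl and Et3N in CH2Cl2 would pass through the mesylate F3 and eliminate to the cross-conjugated dienone F4. Warming F4 in toluene, with daylight or a trace of iodine to equilibrate the exocyclic alkene, should let the isomer whose diene chain lies syn to the C10 carbonyl close to the 2H-pyran 16.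

2. Step 8 (addition–elimination with the tertiary alkoxide). Attack of the bulky alkoxide at the fully substituted C10 may be slow, so that reversible addition to the formyl group or desilylation of the ring B silyl ether (para to the electron-poor alkene) competes. Fallback: the C10–O bond is made with a slimmer, less basic alkynyl alkoxide and the vinyl group is revealed afterwards, setting out from 11 and returning at 14. 2-Methylbut-3-yn-2-ol and KN(SiMe3)2 in THF would give potassium 2-methylbut-3-yn-2-olate F5, which should displace chloride from 11 to give the propargylic enol ether F6. Semi-hydrogenation of the terminal alkyne over Lindlar catalyst (Pd on CaCO3 poisoned with Pb(OAc)2, quinoline, H2 at 1 atm, EtOAc) would then give 14.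

3. Step 7 (chloroformylation). Hydrogen chloride released during the reaction may add to the prenyl alkene or loosen a silyl ether, and the electron-rich ring A may be formylated at C4. Fallback: the one-carbon unit is introduced under neutral conditions and the chloride in a separate acid-free step, setting out from 9 and returning at 10. Heating 9 with N,N-dimethylformamide dimethyl acetal in toluene at 80 °C should give the enaminone F7. Oxalyl chloride in CH2Cl2 at −20 °C would convert F7 into the chloride salt 10 with loss of only CO and CO2, and 10 is hydrolysed to 11 as in step 7.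

**Further compounds**
F1 | step 10 | lithium enolate of 9 (lithium 2-(3-methylbut-2-enyl)-3,7-bis(triisopropylsilyloxy)dibenzo[b,f]oxepin-10-olate) | CC(C)=CCc1cc2c(cc1O[Si](C(C)C)(C(C)C)C(C)C)Oc1cc(O[Si](C(C)C)(C(C)C)C(C)C)ccc1C([O-])=C2.[Li+]
F2 | step 10 | 11-(1-hydroxy-3-methylbut-2-enyl)-2-(3-methylbut-2-enyl)-3,7-bis(triisopropylsilyloxy)dibenzo[b,f]oxepin-10(11H)-one (mixture of diastereomers) | CC(C)=CCc1cc2c(cc1O[Si](C(C)C)(C(C)C)C(C)C)Oc1cc(O[Si](C(C)C)(C(C)C)C(C)C)ccc1C(=O)C2C(O)C=C(C)C
F3 | step 10 | methanesulfonate of F2 (mixture of diastereomers) | CC(C)=CCc1cc2c(cc1O[Si](C(C)C)(C(C)C)C(C)C)Oc1cc(O[Si](C(C)C)(C(C)C)C(C)C)ccc1C(=O)C2C(OS(C)(=O)=O)C=C(C)C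
F4 | step 10 | 11-(3-methylbut-2-enylidene)-2-(3-methylbut-2-enyl)-3,7-bis(triisopropylsilyloxy)dibenzo[b,f]oxepin-10(11H)-one (mixture of alkene isomers) | CC(C)=CCc1cc2c(cc1O[Si](C(C)C)(C(C)C)C(C)C)Oc1cc(O[Si](C(C)C)(C(C)C)C(C)C)ccc1C(=O)C2=CC=C(C)C
F5 | step 8 | potassium 2-methylbut-3-yn-2-olate | C#CC(C)(C)[O-].[K+]
F6 | step 8 | 10-(2-methylbut-3-yn-2-yloxy)-2-(3-methylbut-2-enyl)-3,7-bis(triisopropylsilyloxy)dibenzo[b,f]oxepine-11-carbaldehyde | CC(C)=CCc1cc2c(cc1O[Si](C(C)C)(C(C)C)C(C)C)Oc1cc(O[Si](C(C)C)(C(C)C)C(C)C)ccc1C(OC(C)(C)C#C)=C2C=O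
F7 | step 7 | 11-[(dimethylamino)methylidene]-2-(3-methylbut-2-enyl)-3,7-bis(triisopropylsilyloxy)dibenzo[b,f]oxepin-10(11H)-one | CC(C)=CCc1cc2c(cc1O[Si](C(C)C)(C(C)C)C(C)C)Oc1cc(O[Si](C(C)C)(C(C)C)C(C)C)ccc1C(=O)C2=CN(C)C
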